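**Retrosynthetic overview**
1. Target 23 is unmasked from diaryl ether 21 by benzyl ester hydrogenolysis and acetonide saponification; the C6–O–C4' ether bond of 21 comes from Pd-catalysed etherification of ring A triflate 11 with ring B phenol 20.
2. The strategy rests on ring A: heptyl (C2), carboxyl (C1) and an oxygen (C6) sit on three adjacent carbons, with the C4 methoxy para to the carboxyl. This is the footprint of a carbon nucleophile and CO2 adding across the C1–C2 bond of 3,5-dimethoxybenzyne, so acid 8 comes from 1-fluoro-3,5-dimethoxybenzene 3, two heptyllithium and CO2; the C6 methoxy is then cleaved by chelation to the carboxyl.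
3. Ring B (C1' CO2H, C2' OH, C4' O-aryl, C5' OMe, C6' heptyl) comes from aldol aromatization of diketo-dioxinone 19, built from 2,2,6-trimethyl-4H-1,3-dioxin-4-one, methoxyacetyl chloride (which supplies the C5' methoxy that a plain resorcylate synthesis would lack) and an octanoyl unit.
4. Ring order: ring A is bought as a benzene ring and only substituted (steps 2–5); the ring B benzene ring is the only ring formed (step 9), before the two rings are joined (step 10).

Key step: step 2

Remark: the target has no stereocentre, so no route compound carries a stereodescriptor. Locants C1–C6 (ring A) and C1'–C6' (ring B) count from the carboxyl-bearing carbon of each ring.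

**Route**

Step 1
Reactants: 1 1-bromoheptane
Product: 2 heptyllithium (ethereal solution, filtered and titrated)
Conditions: Li wire (ca. 1% Na, 2.2 equiv), Et2O, −20 → −10 °C, Ar
Reagents that add atoms: lithium, [Li]
Why: Reductive lithiation of a primary alkyl bromide by lithium metal (two single-electron transfers at the metal surface) is the classical preparation of n-alkyllithiums, and cold, slow addition in ether should keep Wurtz coupling low.

Step 2
Reactants: 3 1-fluoro-3,5-dimethoxybenzene; 2 heptyllithium; 4 carbon dioxide
Product: 8 2-heptyl-4,6-dimethoxybenzoic acid, via 2-fluoro-4,6-dimethoxyphenyllithium 5 (not isolated), via 3,5-dimethoxybenzyne 6 (not isolated), via 2-heptyl-4,6-dimethoxyphenyllithium 7 (not isolated)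
Conditions: 3 added dropwise to 2 (2.5 equiv), THF/Et2O, −78 → 0 °C; then −78 °C, dry CO2 gas, → rt; 1 M HCl
Reagents that add atoms: none
Why: Heptyllithium first removes the proton of 3 that lies between fluorine and a methoxy group, the site acidified by both, to give 5, which on warming ejects LiF and becomes aryne 6. A second heptyllithium then adds across the strained triple bond at the former C–F carbon, because the flanking methoxy distorts and polarises the aryne so that negative charge develops on the carbon next to oxygen, and the resulting aryllithium 7 is carboxylated by CO2. The closest known reaction type is alkyllithium addition to a 3-alkoxyaryne generated from an ortho-fluoroaryllithium with electrophilic trapping of the adduct, as practised for 5-alkylresorcinol ethers and 6-alkyl-2-methoxybenzoic acids. No ring is closed and no stereocentre is formed; the step makes the C2–heptyl and C1–CO2H bonds of ring A in one flask. The selectivities needed are metalation beside fluorine and delivery of heptyl meta to the neighbouring methoxy: the mirror symmetry of 3 makes both F/OMe-flanked sites equivalent, an anion formed between the two methoxy groups cannot eliminate and should revert by proton exchange as 5 is drained, and 7 has no halogen beside lithium and so cannot form a second aryne. Adding 3 to an excess of 2 should keep 7 from competing with heptyllithium for aryne 6.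

Step 3
Reactants: 8 2-heptyl-4,6-dimethoxybenzoic acid
Product: 9 2-heptyl-6-hydroxy-4-methoxybenzoic acid
Conditions: BCl3 (1 M in CH2Cl2, 3 equiv), CH2Cl2, −78 → 0 °C; H2O
Reagents that add atoms: none
Why: Chelation-directed Lewis acid O-demethylation: boron bound at the carboxyl also coordinates the C6 methoxy oxygen in a six-membered chelate, so chloride removes only that methyl as chloromethane while the unchelated C4 methoxy should survive at low temperature.

Step 4
Reactants: 9 2-heptyl-6-hydroxy-4-methoxybenzoic acid
Product: 10 benzyl 2-heptyl-6-hydroxy-4-methoxybenzoate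
Conditions: BnBr (1.1 equiv), KHCO3 (1.2 equiv), DMF, rt
Reagents that add atoms: benzyl bromide, BrCc1ccccc1
Why: Carboxylate O-alkylation (SN2 esterification): KHCO3 ionises only the carboxylic acid and leaves the hydrogen-bonded C6 phenol untouched, and alkylation at the carboxylate oxygen is not slowed by the two ortho substituents that would block a Fischer esterification.

Step 5
Reactants: 10 benzyl 2-heptyl-6-hydroxy-4-methoxybenzoate
Product: 11 benzyl 2-heptyl-4-methoxy-6-{[(trifluoromethyl)sulfonyl]oxy}benzoate
Conditions: Tf2O (1.2 equiv), pyridine, CH2Cl2, 0 °C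
Reagents that add atoms: trifluoromethanesulfonic anhydride, O=S(=O)(OS(=O)(=O)C(F)(F)F)C(F)(F)F
Why: O-Sulfonylation of the phenol turns the C6 oxygen into an aryl triflate, a pseudohalide that the ortho ester activates for oxidative addition.

Step 6
Reactants: 12 octanoyl chloride
Product: 13 N-methoxy-N-methyloctanamide
Conditions: MeNH(OMe)·HCl (1.1 equiv), Et3N (2.2 equiv), CH2Cl2, 0 °C → rt
Reagents that add atoms: N,O-dimethylhydroxylamine hydrochloride, CNOC.Cl
Why: Nucleophilic acyl substitution (Schotten–Baumann-type amidation) should give the Weinreb amide, an acyl donor that acylates enolates at carbon without double addition.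

Step 7
Reactants: 14 2,2,6-trimethyl-4H-1,3-dioxin-4-one; 15 methoxyacetyl chloride
Product: 17 6-(3-methoxy-2-oxopropyl)-2,2-dimethyl-4H-1,3-dioxin-4-one, via lithium 2,2-dimethyl-6-methylidene-6H-1,3-dioxin-4-olate 16 (not isolated)
Conditions: 14 (2.2 equiv), LiN(SiMe3)2 (2.2 equiv), THF, −78 °C; 15 (1.0 equiv), −78 °C; aq. NH4Cl
Reagents that add atoms: none
Why: Claisen-type γ-acylation of a vinylogous ester dienolate: the base removes a C6-methyl proton of 14 and dienolate 16 attacks the acid chloride through its exocyclic carbon, while the second equivalent of 16 takes up the more acidic proton of 17 so that it is not acylated twice.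

Step 8
Reactants: 17 6-(3-methoxy-2-oxopropyl)-2,2-dimethyl-4H-1,3-dioxin-4-one; 13 N-methoxy-N-methyloctanamide
Product: 19 6-(3-methoxy-2,4-dioxoundecyl)-2,2-dimethyl-4H-1,3-dioxin-4-one, via dilithium 1,3-bis(enolate) dianion 18 (not isolated)
Conditions: LiN(iPr)2 (2.2 equiv), THF, −78 °C; 13 (0.8 equiv), −78 → −30 °C; cold aq. NH4Cl
Reagents that add atoms: none
Why: Crossed Claisen condensation of a β-dicarbonyl-type dianion: the second deprotonation of 17 can only occur at the methoxy-bearing CH2, this last-formed enolate carbon of 18 is the more nucleophilic one, and the Weinreb amide acylates it at carbon to give the 2-methoxy-1,3-diketone, which is then shielded from further attack as its enolate.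

Step 9
Reactants: 19 6-(3-methoxy-2,4-dioxoundecyl)-2,2-dimethyl-4H-1,3-dioxin-4-one
Product: 20 5-heptyl-7-hydroxy-6-methoxy-2,2-dimethyl-4H-1,3-benzodioxin-4-one
Conditions: Et3N (2 equiv), CH2Cl2, rt
Reagents that add atoms: none
Why: Base-mediated intramolecular aldol condensation with aromatization (biomimetic polyketide cyclization): the dienolate of 19 attacks the heptyl ketone through dioxinone C5 in a 6-(enolexo)-exo-trig closure, and loss of water with enolization of the remaining ring ketone gives the ring B benzene ring with C4' OH free, C5' OMe and C6' heptyl in place and C1'/C2' still masked as the acetonide.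

Step 10
Reactants: 11 benzyl 2-heptyl-4-methoxy-6-{[(trifluoromethyl)sulfonyl]oxy}benzoate; 20 5-heptyl-7-hydroxy-6-methoxy-2,2-dimethyl-4H-1,3-benzodioxin-4-one
Product: 21 benzyl 2-heptyl-6-[(5-heptyl-6-methoxy-2,2-dimethyl-4-oxo-4H-1,3-benzodioxin-7-yl)oxy]-4-methoxybenzoate
Conditions: Pd(OAc)2 (5 mol %), 2-di-tert-butylphosphino-2',4',6'-triisopropylbiphenyl (10 mol %), K3PO4 (2 equiv), toluene, 100 °C
Reagents that add atoms: none
Why: Palladium-catalysed C–O cross-coupling (Buchwald–Hartwig diaryl ether synthesis): zerovalent palladium formed from Pd(OAc)2 inserts into the C–OTf bond activated by the ortho ester, the phenoxide of 20 replaces triflate on palladium, and the bulky di-tert-butyl biarylphosphine forces C–O reductive elimination, while sparingly soluble K3PO4 keeps the free phenoxide concentration low.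

Step 11
Reactants: 21 benzyl 2-heptyl-6-[(5-heptyl-6-methoxy-2,2-dimethyl-4-oxo-4H-1,3-benzodioxin-7-yl)oxy]-4-methoxybenzoate
Product: 22 2-heptyl-6-[(5-heptyl-6-methoxy-2,2-dimethyl-4-oxo-4H-1,3-benzodioxin-7-yl)oxy]-4-methoxybenzoic acid
Conditions: H2 (1 atm), Pd/C (10 wt %), EtOAc, rt
Reagents that add atoms: none
Why: Catalytic hydrogenolysis of the benzylic C–O bond frees the hindered ring A acid under neutral conditions that leave the diaryl ether, the aryl methyl ethers and the benzodioxinone untouched.

Step 12
Reactants: 22 2-heptyl-6-[(5-heptyl-6-methoxy-2,2-dimethyl-4-oxo-4H-1,3-benzodioxin-7-yl)oxy]-4-methoxybenzoic acid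
Product: 23 4-(2-carboxy-3-heptyl-5-methoxyphenoxy)-2-heptyl-6-hydroxy-3-methoxybenzoic acid (target CNP0151337.0)
Conditions: 5 M aq. KOH, DMSO, 70 °C; then 0 °C, 1 M HCl to pH 2, EtOAc extraction
Reagents that add atoms: potassium hydroxide, [K+].[OH-]
Why: Saponification of the salicylate acetonide: hydroxide adds to the lactone carbonyl, the hemiketal alkoxide so released loses acetone to unveil the C2' phenoxide and C1' carboxylate, and cold acidification should give the diacid without decarboxylation of the ring B β-resorcylic-type acid.

**Compound list**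
1 | 1-bromoheptane | CCCCCCCBr | starting material
2 | heptyllithium | [Li]CCCCCCC | intermediate
3 | 1-fluoro-3,5-dimethoxybenzene | COc1cc(F)cc(OC)c1 | starting material
4 | carbon dioxide | O=C=O | starting material
5 | 2-fluoro-4,6-dimethoxyphenyllithium | [Li]c1c(F)cc(OC)cc1OC | intermediate
6 | 3,5-dimethoxybenzyne | COC1=CC(OC)=CC#C1 | intermediate
7 | 2-heptyl-4,6-dimethoxyphenyllithium | [Li]c1c(CCCCCCC)cc(OC)cc1OC | intermediate
8 | 2-heptyl-4,6-dimethoxybenzoic acid | CCCCCCCc1cc(OC)cc(OC)c1C(=O)O | intermediate
9 | 2-heptyl-6-hydroxy-4-methoxybenzoic acid | CCCCCCCc1cc(OC)cc(O)c1C(=O)O | intermediate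
10 | benzyl 2-heptyl-6-hydroxy-4-methoxybenzoate | CCCCCCCc1cc(OC)cc(O)c1C(=O)OCc1ccccc1 | intermediate
11 | benzyl 2-heptyl-4-methoxy-6-{[(trifluoromethyl)sulfonyl]oxy}benzoate | CCCCCCCc1cc(OC)cc(OS(=O)(=O)C(F)(F)F)c1C(=O)OCc1ccccc1 | intermediate
12 | octanoyl chloride | CCCCCCCC(=O)Cl | starting material
13 | N-methoxy-N-methyloctanamide | CCCCCCCC(=O)N(C)OC | intermediate
14 | 2,2,6-trimethyl-4H-1,3-dioxin-4-one | CC1=CC(=O)OC(C)(C)O1 | starting material
15 | methoxyacetyl chloride | COCC(=O)Cl | starting material
16 | lithium 2,2-dimethyl-6-methylidene-6H-1,3-dioxin-4-olate | C=C1C=C(O[Li])OC(C)(C)O1 | intermediate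
17 | 6-(3-methoxy-2-oxopropyl)-2,2-dimethyl-4H-1,3-dioxin-4-one | COCC(=O)CC1=CC(=O)OC(C)(C)O1 | intermediate
18 | dilithium 1,3-bis(enolate) dianion of 17 | COC=C(O[Li])C=C1C=C(O[Li])OC(C)(C)O1 | intermediate
19 | 6-(3-methoxy-2,4-dioxoundecyl)-2,2-dimethyl-4H-1,3-dioxin-4-one | CCCCCCCC(=O)C(OC)C(=O)CC1=CC(=O)OC(C)(C)O1 | intermediate
20 | 5-heptyl-7-hydroxy-6-methoxy-2,2-dimethyl-4H-1,3-benzodioxin-4-one | CCCCCCCc1c(OC)c(O)cc2OC(C)(C)OC(=O)c12 | intermediate
21 | benzyl 2-heptyl-6-[(5-heptyl-6-methoxy-2,2-dimethyl-4-oxo-4H-1,3-benzodioxin-7-yl)oxy]-4-methoxybenzoate | CCCCCCCc1cc(OC)cc(Oc2cc3OC(C)(C)OC(=O)c3c(CCCCCCC)c2OC)c1C(=O)OCc1ccccc1 | intermediate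
22 | 2-heptyl-6-[(5-heptyl-6-methoxy-2,2-dimethyl-4-oxo-4H-1,3-benzodioxin-7-yl)oxy]-4-methoxybenzoic acid | CCCCCCCc1cc(OC)cc(Oc2cc3OC(C)(C)OC(=O)c3c(CCCCCCC)c2OC)c1C(=O)O | intermediate
23 | 4-(2-carboxy-3-heptyl-5-methoxyphenoxy)-2-heptyl-6-hydroxy-3-methoxybenzoic acid | CCCCCCCc1cc(OC)cc(Oc2cc(O)c(C(=O)O)c(CCCCCCC)c2OC)c1C(=O)O | target

**Count**
Total steps: 12. Longest linear sequence: 8 steps (steps 1, 2, 3, 4, 5, 10, 11, 12, from 1-bromoheptane); the ring B branch (steps 6 or 7, 8, 9) joins at step 10.

**Steps most likely to fail**

Step 10. The triflyl group of the ester-activated triflate 11 may be transferred to the phenoxide of 20 (S–O cleavage), or the cycle may stall at the arylpalladium phenoxide because a para-acyl, ortho-methoxy phenoxide eliminates reductively only slowly. The fallback replaces palladium C–O reductive elimination by copper-mediated oxidative coupling. Setting out from 11, Miyaura borylation (bis(pinacolato)diboron, PdCl2(dppf) with dppf = 1,1'-bis(diphenylphosphino)ferrocene, KOAc, dioxane, 90 °C) should give benzyl 2-heptyl-4-methoxy-6-(4,4,5,5-tetramethyl-1,3,2-dioxaborolan-2-yl)benzoate F1. Chan–Lam–Evans etherification of F1 with phenol 20 (Cu(OAc)2, pyridine, 4 Å molecular sieves, MeCN, air, 50 °C) comes back to the route at 21.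

Step 8. Proton transfer from the product or O-acylation may outrun C-acylation at the hindered, methoxy-bearing terminus of the dianion, so that conversion stalls, and the diketo-dioxinone may condense with itself during the basic quench. The fallback replaces the Claisen acylation by aldol addition and oxidation. Setting out from 17, the dianion 18 (LiN(iPr)2, THF, −78 °C) is added to octanal (CCCCCCCC=O) to give 6-(4-hydroxy-3-methoxy-2-oxoundecyl)-2,2-dimethyl-4H-1,3-dioxin-4-one F2 as a mixture of diastereomers. Oxidation with Dess–Martin periodinane (CH2Cl2, 0 °C → rt) removes both stereocentres and comes back to the route at 19.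

Step 2. Substrate may be lost by metalation between the two methoxy groups, aryllithium 7 may add to aryne 6 before CO2 is admitted, and carboxylation of the doubly ortho-substituted 7 may stay incomplete, all of which lower the yield and leave acidic by-products. The fallback introduces heptyl by cross-coupling and the carboxyl carbon by electrophilic formylation. Setting out from 1, magnesium in THF gives heptylmagnesium bromide F3. Kumada coupling with commercial 1-bromo-3,5-dimethoxybenzene (COc1cc(Br)cc(OC)c1; PdCl2(dppf), THF, reflux) gives 1-heptyl-3,5-dimethoxybenzene F4. Vilsmeier–Haack formylation (POCl3, DMF, 0 → 60 °C) should go para to one methoxy and ortho to the other, not between the two, and give 2-heptyl-4,6-dimethoxybenzaldehyde F5. Pinnick oxidation (NaClO2, NaH2PO4, 2-methyl-2-butene, t-BuOH/H2O) comes back to the route at 8.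

**Further compounds**
F1 | step 10 | benzyl 2-heptyl-4-methoxy-6-(4,4,5,5-tetramethyl-1,3,2-dioxaborolan-2-yl)benzoate | CCCCCCCc1cc(OC)cc(B2OC(C)(C)C(C)(C)O2)c1C(=O)OCc1ccccc1
F2 | step 8 | 6-(4-hydroxy-3-methoxy-2-oxoundecyl)-2,2-dimethyl-4H-1,3-dioxin-4-one (mixture of diastereomers) | CCCCCCCC(O)C(OC)C(=O)CC1=CC(=O)OC(C)(C)O1
F3 | step 2 | heptylmagnesium bromide | CCCCCCC[Mg]Br
F4 | step 2 | 1-heptyl-3,5-dimethoxybenzene | CCCCCCCc1cc(OC)cc(OC)c1
F5 | step 2 | 2-heptyl-4,6-dimethoxybenzaldehyde | CCCCCCCc1cc(OC)cc(OC)c1C=O
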